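**Retrosynthetic overview** (ring A = dibromo ring, ring B = tribromo ring)
1. Target ⇒ its ring A methyl ether; the last step is a BBr3 demethylation.
2. Key disconnection: the diaryl ether bond between the ring A oxygen and the ring B carbon ⇒ 3,5-dibromo-2-methoxyphenol + a tribromo ortho-quinone diazide. They are joined by a new rhodium-carbene O–H insertion that also delivers the free ring B hydroxyl.
3. Ring B piece ⇐ diazotisation ⇐ nitro reduction ⇐ double bromination of 5-bromo-2-nitrophenol, where all directing effects converge.
4. Ring A piece ⇐ Baeyer–Villiger oxidation/methanolysis ⇐ O-methylation of 3,5-dibromosalicylaldehyde.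
5. No ring is built. Both benzene rings are bought intact, ring B is finished first and ring A second, and all five bromines are in place before the coupling.

**Assumption:** the target has no stereocentre and no configurationally stable axis. It is achiral, so "the single enantiomer given" is the one constitution drawn and no stereocontrol is needed.

**Step 1**
Reactants: 1 5-bromo-2-nitrophenol
Product: 2 2,3,4-tribromo-6-nitrophenol
Conditions: Br2 (2.4 equiv), AcOH, rt then 85 °C
Reagents that add atoms: bromine, BrBr
Why: Electrophilic aromatic bromination in which OH (ortho/para), NO2 (meta) and the bromine already present (ortho) all direct to the same two free positions, so only one tribromide can form.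

**Step 2**
Reactants: 2 2,3,4-tribromo-6-nitrophenol
Product: 3 6-amino-2,3,4-tribromophenol
Conditions: SnCl2·2H2O (4 equiv), conc. HCl, EtOH, 60 °C
Reagents that add atoms: none
Why: Stoichiometric nitro reduction by divalent tin proceeds by electron and proton transfer and leaves aryl bromides untouched, unlike catalytic hydrogenation.

**Step 3**
Reactants: 3 6-amino-2,3,4-tribromophenol
Product: 5 2,3,4-tribromo-6-diazocyclohexa-2,4-dien-1-one, via diazonium chloride 4 (not isolated)
Conditions: NaNO2 (1.1 equiv), 6 M HCl, MeCN–H2O, 0 °C; then aq. NaHCO3 to pH 7, CH2Cl2 extraction, dark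
Reagents that add atoms: sodium nitrite, [Na+].[O-]N=O
Why: Classical diazotisation of an ortho-aminophenol, in which the very acidic OH of the diazonium salt loses its proton on neutralisation to give the neutral, extractable ortho-quinone diazide.

**Step 4**
Reactants: 6 3,5-dibromo-2-hydroxybenzaldehyde (3,5-dibromosalicylaldehyde)
Product: 7 3,5-dibromo-2-methoxybenzaldehyde
Conditions: MeI (1.5 equiv), K2CO3, DMF, rt
Reagents that add atoms: iodomethane, CI
Why: Williamson ether synthesis (SN2 on MeI) of an acidic phenol, with no other alkylatable site in the molecule.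

**Step 5**
Reactants: 7 3,5-dibromo-2-methoxybenzaldehyde
Product: 9 3,5-dibromo-2-methoxyphenol, via aryl formate 8 (not isolated)
Conditions: mCPBA (1.5 equiv), CH2Cl2, 40 °C; then MeOH, Et3N (0.1 equiv), rt
Reagents that add atoms: 3-chloroperoxybenzoic acid (mCPBA), OOC(=O)c1cccc(Cl)c1
Why: Baeyer–Villiger (Dakin-type) oxidation in which the ortho-methoxyaryl group of the Criegee adduct migrates to oxygen in preference to hydride, and the resulting formate is transesterified by methanol.

**Step 6**
Reactants: 5 2,3,4-tribromo-6-diazocyclohexa-2,4-dien-1-one; 9 3,5-dibromo-2-methoxyphenol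
Product: 11 2,3,4-tribromo-6-(3,5-dibromo-2-methoxyphenoxy)phenol, via rhodium quinoid carbene 10 (not isolated)
Conditions: Rh2(esp)2 (2 mol %; esp = 3,3'-(1,3-phenylene)bis(2,2-dimethylpropanoate)), 9 (2 equiv), 4 Å MS, PhCF3, 60 °C, dark; 5 in ClCH2CH2Cl added over 6 h
Reagents that add atoms: none
Why: Proposed new method: aromatising O–H insertion of a rhodium quinoid carbene into a phenol, used as a base-free, copper- and palladium-free diaryl ether synthesis; the diazo carbon of 5 binds an axial site of the divalent-rhodium dimer and loses N2 to give the strongly electrophilic carbene 10, the hydroxyl oxygen of 9 adds to the carbene carbon, and the neighbouring carbonyl oxygen takes up the proton through a five-membered hydrogen-bonded array, so that rearomatisation together with N2 loss makes C–O bond formation irreversible and places the ether and the free OH on adjacent carbons exactly as programmed by the aminophenol; Wolff ring contraction is a free-carbene or photochemical path and is held back by metal binding, darkness and the mild temperature, slow addition of 5 holds back its dimerisation, the absence of base holds back azo coupling, the bromines of 9 shut down arene C–H attack and cyclopropanation, and no C–Br bond can react because no low-valent metal is present; the closest known reaction types are the dirhodium-catalysed O–H insertion of diazonaphthoquinones into aliphatic alcohols and of alpha-diazocarbonyl compounds into phenols, neither of which, as far as I know, has been shown for a monocyclic polyhalogenated ortho-quinone diazide with a phenol as partner.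

**Step 7**
Reactants: 11 2,3,4-tribromo-6-(3,5-dibromo-2-methoxyphenoxy)phenol
Product: 13 2,3,4-tribromo-6-(3,5-dibromo-2-hydroxyphenoxy)phenol (target), via bis(dibromoboryl) derivative 12 (not isolated)
Conditions: BBr3 (4 equiv), CH2Cl2, −78 °C to rt; then H2O, 0 °C
Reagents that add atoms: none
Why: Lewis-acid aryl methyl ether cleavage (bromide SN2 on the BBr3-activated methyl group), to which the diaryl ether and the aryl bromides are inert, followed by hydrolysis of the B–O bonds.

**Compound list**
1 | 5-bromo-2-nitrophenol | Oc1cc(Br)ccc1[N+](=O)[O-] | starting material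
2 | 2,3,4-tribromo-6-nitrophenol | Oc1c(Br)c(Br)c(Br)cc1[N+](=O)[O-] | intermediate
3 | 6-amino-2,3,4-tribromophenol | Nc1cc(Br)c(Br)c(Br)c1O | intermediate
4 | 3,4,5-tribromo-2-hydroxybenzenediazonium chloride (not isolated) | Oc1c(Br)c(Br)c(Br)cc1[N+]#N.[Cl-] | intermediate
5 | 2,3,4-tribromo-6-diazocyclohexa-2,4-dien-1-one (ortho-quinone diazide) | O=C1C(Br)=C(Br)C(Br)=CC1=[N+]=[N-] | intermediate
6 | 3,5-dibromo-2-hydroxybenzaldehyde | O=Cc1cc(Br)cc(Br)c1O | starting material
7 | 3,5-dibromo-2-methoxybenzaldehyde | COc1c(Br)cc(Br)cc1C=O | intermediate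
8 | 3,5-dibromo-2-methoxyphenyl formate (not isolated) | COc1c(Br)cc(Br)cc1OC=O | intermediate
9 | 3,5-dibromo-2-methoxyphenol | COc1c(Br)cc(Br)cc1O | intermediate
10 | Rh2(esp)2(3,4,5-tribromo-6-oxocyclohexa-2,4-dien-1-ylidene), carbene bound axially to one rhodium (not isolated) | O=C1C(Br)=C(Br)C(Br)=CC1=[Rh+2].[Rh+2].[O-]C(=O)C(C)(C)Cc1cccc(CC(C)(C)C([O-])=O)c1.[O-]C(=O)C(C)(C)Cc1cccc(CC(C)(C)C([O-])=O)c1 | intermediate
11 | 2,3,4-tribromo-6-(3,5-dibromo-2-methoxyphenoxy)phenol | COc1c(Br)cc(Br)cc1Oc1cc(Br)c(Br)c(Br)c1O | intermediate
12 | dibromo{2,3,4-tribromo-6-[3,5-dibromo-2-(dibromoboryloxy)phenoxy]phenoxy}borane (not isolated) | BrB(Br)Oc1c(Br)cc(Br)cc1Oc1cc(Br)c(Br)c(Br)c1OB(Br)Br | intermediate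
13 | 2,3,4-tribromo-6-(3,5-dibromo-2-hydroxyphenoxy)phenol (achiral) | Oc1c(Br)cc(Br)cc1Oc1cc(Br)c(Br)c(Br)c1O | target

**Total step count:** 7.
**Longest linear sequence:** 5 steps (1 → 2 → 3 → 5 → 11 → 13, that is steps 1, 2, 3, 6 and 7).

**Three steps most likely to fail**

**Step 6 (the proposed new coupling).**
- Risks: Wolff contraction, attack of the product phenol on a second carbene, azo coupling, and dimerisation of the carbene. The dimer would be a hexabromodibenzo-para-dioxin and must be treated as highly toxic.
- The fallback is known chemistry throughout. It sets out from 5, with 9 as partner, and comes back to the route at 12.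
- Aqueous HCl turns 5 back into 4, and KI then gives 2,3,4-tribromo-6-iodophenol F1 by iodo-dediazoniation. MeI/K2CO3 in DMF gives 1,2,3-tribromo-5-iodo-4-methoxybenzene F2.
- mCPBA and TsOH·H2O in MeCN oxidise F2 to the trivalent-iodine species 1,2,3-tribromo-5-[hydroxy(tosyloxy)iodo]-4-methoxybenzene F3. This is trapped in the same flask by 1,3,5-trimethoxybenzene as (3,4,5-tribromo-2-methoxyphenyl)(2,4,6-trimethoxyphenyl)iodonium tosylate F4.
- Metal-free O-arylation of 9 by F4 (K2CO3, MeCN, 60 °C) transfers the electron-poor aryl group and gives 1,2,3-tribromo-5-(3,5-dibromo-2-methoxyphenoxy)-4-methoxybenzene F5.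
- BBr3 in CH2Cl2 cleaves both methyl ethers of F5 to 12, which is hydrolysed to 13 as in step 7.

**Step 5 (Baeyer–Villiger oxidation).**
- Risk: the methoxy group is flanked on both sides and twisted out of conjugation, so it is a weak donor. Hydride migration to the benzoic acid may then compete with aryl migration.
- The fallback makes 9 unnecessary by placing the ring A bromines last. It sets out from 5 and comes back to the route at 13. It still relies on the step 6 coupling.
- The step 6 coupling is run on 5 (through 10) with commercial 2-methoxyphenol and gives 2,3,4-tribromo-6-(2-methoxyphenoxy)phenol F6.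
- BBr3 converts F6 into dibromo{2,3,4-tribromo-6-[2-(dibromoboryloxy)phenoxy]phenoxy}borane F7, and water releases 2,3,4-tribromo-6-(2-hydroxyphenoxy)phenol F8.
- Br2 (2.0 equiv) in AcOH at 0 °C to rt brominates only ring A, ortho and para to its free OH. Ring B is deactivated and its single free position is meta to its own OH. The product is 13.

**Step 3 (diazotisation and handling of the diazide).**
- Risks: the amine is weakly basic and poorly soluble, and 5 is light-sensitive and potentially explosive when dry.
- The fallback replaces aqueous nitrous acid chemistry and isolation of neutral 5 by anhydrous nitrosonium chemistry with a storable salt. It sets out from 3 and comes back to the route at 5.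
- NOBF4 in MeCN at −20 °C, followed by precipitation with Et2O, gives crystalline 3,4,5-tribromo-2-hydroxybenzenediazonium tetrafluoroborate F9.
- F9 is stirred with solid NaHCO3 in ClCH2CH2Cl just before use. The filtered and dried solution of 5 goes straight into the syringe pump of step 6.

**Further compounds**
F1 | step 6 | 2,3,4-tribromo-6-iodophenol | Oc1c(I)cc(Br)c(Br)c1Br
F2 | step 6 | 1,2,3-tribromo-5-iodo-4-methoxybenzene | COc1c(I)cc(Br)c(Br)c1Br
F3 | step 6 | 1,2,3-tribromo-5-[hydroxy(tosyloxy)iodo]-4-methoxybenzene | COc1c(Br)c(Br)c(Br)cc1I(O)OS(=O)(=O)c1ccc(C)cc1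
F4 | step 6 | (3,4,5-tribromo-2-methoxyphenyl)(2,4,6-trimethoxyphenyl)iodonium tosylate | COc1c(Br)c(Br)c(Br)cc1[I+]c1c(OC)cc(OC)cc1OC.Cc1ccc(cc1)S(=O)(=O)[O-]
F5 | step 6 | 1,2,3-tribromo-5-(3,5-dibromo-2-methoxyphenoxy)-4-methoxybenzene | COc1c(Br)cc(Br)cc1Oc1cc(Br)c(Br)c(Br)c1OC
F6 | step 5 | 2,3,4-tribromo-6-(2-methoxyphenoxy)phenol | COc1ccccc1Oc1cc(Br)c(Br)c(Br)c1O
F7 | step 5 | dibromo{2,3,4-tribromo-6-[2-(dibromoboryloxy)phenoxy]phenoxy}borane | BrB(Br)Oc1ccccc1Oc1cc(Br)c(Br)c(Br)c1OB(Br)Br
F8 | step 5 | 2,3,4-tribromo-6-(2-hydroxyphenoxy)phenol | Oc1ccccc1Oc1cc(Br)c(Br)c(Br)c1O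
F9 | step 3 | 3,4,5-tribromo-2-hydroxybenzenediazonium tetrafluoroborate | Oc1c(Br)c(Br)c(Br)cc1[N+]#N.F[B-](F)(F)F
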